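## Retrosynthetic overview

1. Target ⇒ N-Boc 3-epi-alcohol + (2E)-oct-2-enoic acid: a Mitsunobu inversion attaches the ester and corrects C3 in one operation.
2. cis-Decahydroquinoline ⇒ cis-octahydroindol-2-yl ethanol: aziridinium ring expansion (pyrrolidine to piperidine); two SN2 inversions fix C2 and C3.
3. Octahydroindole ⇒ (2S)-indoline-2-carboxylate ⇒ indole-2-carboxylate: one asymmetric hydrogenation sets a single centre, and an all-cis arene hydrogenation relays it to C4a, C5 and C8a.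
4. 4-Alkylindole ⇒ ethyl 4-bromoindole-2-carboxylate + silyl ether of (R)-oct-7-en-4-ol (B-alkyl Suzuki); the alcohol comes from (R)-2-propyloxirane and allyl Grignard (C5').
5. Ring order: ring A (carbocycle) is the benzene ring of the indole, saturated in step 6; ring B is carried as the pyrrole/pyrrolidine and becomes the piperidine only in step 10.

Assumption: the target is the drawn enantiomer, (2R,3S,4aR,5R,8aS,5'R); in step 5 the PhTRAP antipode is the one that gives the 2S indoline (written as the (S,S)-(R,R) ligand; its mirror image is used if the sense is opposite).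

## Route

Step 1
Reactants: 1 (R)-2-propyloxirane; 2 allylmagnesium bromide
Product: 3 (R)-oct-7-en-4-ol
Conditions: 2 (1.3 equiv), CuI (5 mol%), THF, −30 to 0 °C; then H2O
Reagents that add atoms: none
Why: Copper-assisted Grignard SN2 opening of the terminal epoxide at its unhindered CH2 leaves the stereocentre of 1 untouched, so the 5'R carbinol comes straight from the chiral pool.

Step 2
Reactants: 3 (R)-oct-7-en-4-ol
Product: 4 tert-butyldimethyl{[(4R)-oct-7-en-4-yl]oxy}silane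
Conditions: TBSOTf, 2,6-lutidine, CH2Cl2, 0 °C
Reagents that add atoms: tert-butyldimethylsilyl trifluoromethanesulfonate, CC(C)(C)[Si](C)(C)OS(=O)(=O)C(F)(F)F
Why: Silyl ether formation on a secondary alcohol; the TBS group masks the side-chain hydroxyl through all later steps and is removed in the last one.

Step 3
Reactants: 4 tert-butyldimethyl{[(4R)-oct-7-en-4-yl]oxy}silane; 5 ethyl 4-bromo-1H-indole-2-carboxylate
Product: 7 ethyl 4-[(5R)-5-(tert-butyldimethylsilyloxy)octyl]-1H-indole-2-carboxylate, via B-alkyl-9-BBN adduct 6 (not isolated)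
Conditions: 9-BBN-H (0.5 M in THF), 0 °C to rt; then 5, Pd(dppf)Cl2 (5 mol%), aq K3PO4 (3 M), DMF, 60 °C
Reagents that add atoms: 9-borabicyclo[3.3.1]nonane (9-BBN-H), [H]B1C2CCCC1CCC2 (its boron and bicycle sit only in 6; only its H stays in 7)
Why: Anti-Markovnikov hydroboration of the terminal alkene followed by B-alkyl Suzuki–Miyaura coupling (oxidative addition of the aryl bromide to zerovalent palladium, base-assisted alkyl transfer from boron) forms the C4–C1' bond, and the free indole N–H and the ester are tolerated.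

Step 4
Reactants: 7 ethyl 4-[(5R)-5-(tert-butyldimethylsilyloxy)octyl]-1H-indole-2-carboxylate
Product: 8 1-tert-butyl 2-ethyl 4-[(5R)-5-(tert-butyldimethylsilyloxy)octyl]-1H-indole-1,2-dicarboxylate
Conditions: Boc2O, DMAP (10 mol%), MeCN, rt
Reagents that add atoms: di-tert-butyl dicarbonate, CC(C)(C)OC(=O)OC(=O)OC(C)(C)C
Why: DMAP-catalysed N-acylation (Boc protection) of the indole installs the activating group needed for the asymmetric hydrogenation.

Step 5
Reactants: 8 1-tert-butyl 2-ethyl 4-[(5R)-5-(tert-butyldimethylsilyloxy)octyl]-1H-indole-1,2-dicarboxylate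
Product: 9 1-tert-butyl 2-ethyl (2S)-4-[(5R)-5-(tert-butyldimethylsilyloxy)octyl]-2,3-dihydro-1H-indole-1,2-dicarboxylate
Conditions: [RuCl(p-cymene)((S,S)-(R,R)-PhTRAP)]Cl (2 mol%), Cs2CO3 (10 mol%), H2 (5 MPa), 2-propanol, 60 °C
Reagents that add atoms: none
Why: Kuwano-type asymmetric hydrogenation of an N-Boc indole with the trans-chelating PhTRAP–ruthenium catalyst reduces only the C2=C3 bond and sets C2 as S, the one centre that relays chirality to the whole bicyclic core.

Step 6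
Reactants: 9 1-tert-butyl 2-ethyl (2S)-4-[(5R)-5-(tert-butyldimethylsilyloxy)octyl]-2,3-dihydro-1H-indole-1,2-dicarboxylate
Product: 10 1-tert-butyl 2-ethyl (2S,3aR,4R,7aS)-4-[(5R)-5-(tert-butyldimethylsilyloxy)octyl]octahydro-1H-indole-1,2-dicarboxylate (H2, H3a, H4 and H7a all cis)
Conditions: H2 (6 MPa), Rh on Al2O3 (5 wt% Rh), EtOH, 50 °C
Reagents that add atoms: none
Why: Heterogeneous cis arene hydrogenation: the C2 ester, held pseudo-axial by allylic 1,3-strain against the N-Boc group, blocks one face, so hydrogen reaches C3a, C4 and C7a from the other face and gives the all-cis octahydroindole (the future C4a, C5 and C8a), as in the industrial hydrogenation of (S)-indoline-2-carboxylic acid.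

Step 7
Reactants: 10 1-tert-butyl 2-ethyl (2S,3aR,4R,7aS)-4-[(5R)-5-(tert-butyldimethylsilyloxy)octyl]octahydro-1H-indole-1,2-dicarboxylate
Product: 12 tert-butyl (2S,3aR,4R,7aS)-2-acetyl-4-[(5R)-5-(tert-butyldimethylsilyloxy)octyl]octahydro-1H-indole-1-carboxylate, via Weinreb amide 11 (not isolated)
Conditions: MeNHOMe·HCl (1.6 equiv), MeMgCl (6 equiv), THF, −20 to 0 °C; then H2O
Reagents that add atoms: N,O-dimethylhydroxylamine hydrochloride, CNOC.Cl (its atoms sit only in 11); methylmagnesium chloride, C[Mg]Cl (the new CH3 of 12)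
Why: One-pot Weinreb ketone synthesis: the chloromagnesium amide of MeNHOMe aminolyses the ester faster than MeMgCl adds to it, and the amide then takes up exactly one methyl through a stable magnesium chelate; the cold, non-equilibrating conditions keep C2 from epimerising.

Step 8
Reactants: 12 tert-butyl (2S,3aR,4R,7aS)-2-acetyl-4-[(5R)-5-(tert-butyldimethylsilyloxy)octyl]octahydro-1H-indole-1-carboxylate
Product: 13 tert-butyl (2S,3aR,4R,7aS)-2-[(1S)-1-hydroxyethyl]-4-[(5R)-5-(tert-butyldimethylsilyloxy)octyl]octahydro-1H-indole-1-carboxylate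
Conditions: (R)-2-methyl-CBS-oxazaborolidine (20 mol%), BH3·SMe2, THF, −20 °C; then MeOH
Reagents that add atoms: none
Why: Corey–Bakshi–Shibata reduction: reagent control (methyl small, ring large) and the Felkin–Anh preference of the N-Boc α-amino ketone send hydride to the same face and give the 1S carbinol, threo to C2.

Step 9
Reactants: 13 tert-butyl (2S,3aR,4R,7aS)-2-[(1S)-1-hydroxyethyl]-4-[(5R)-5-(tert-butyldimethylsilyloxy)octyl]octahydro-1H-indole-1-carboxylate
Product: 15 (1S)-1-[(2S,3aR,4R,7aS)-1-benzyl-4-[(5R)-5-(tert-butyldimethylsilyloxy)octyl]octahydro-1H-indol-2-yl]ethan-1-ol, via free amino alcohol 14 (not isolated)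
Conditions: TFA/CH2Cl2 (1:4, anhydrous), 0 °C, 1 h; evaporate; then BnBr, K2CO3, MeCN, 50 °C
Reagents that add atoms: benzyl bromide, BrCc1ccccc1
Why: Boc acidolysis (anhydrous, cold and short, so the secondary TBS ether survives) followed by N-alkylation gives the basic tertiary amine needed for neighbouring-group participation in the next step.

Step 10
Reactants: 15 (1S)-1-[(2S,3aR,4R,7aS)-1-benzyl-4-[(5R)-5-(tert-butyldimethylsilyloxy)octyl]octahydro-1H-indol-2-yl]ethan-1-ol
Product: 19 (2R,3R,4aR,5R,8aS)-1-benzyl-2-methyl-5-[(5R)-5-(tert-butyldimethylsilyloxy)octyl]decahydroquinolin-3-ol, via carbinol trifluoroacetate 16 (not isolated), via bicyclic aziridinium trifluoroacetate 17 (not isolated), via piperidine trifluoroacetate 18 (not isolated)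
Conditions: TFAA (1.2 equiv), THF, −78 °C; Et3N (3 equiv), −78 °C to reflux, 24 h; then aq NaOH (2.5 M), rt
Reagents that add atoms: trifluoroacetic anhydride, O=C(OC(=O)C(F)(F)F)C(F)(F)F (CF3CO groups of 16 to 18; the C3 oxygen of 19 is drawn from the trifluoroacetate pool it supplies)
Why: Cossy-type prolinol-to-piperidinol ring expansion under thermodynamic control: nitrogen displaces the trifluoroacetate (SN2, inversion at the carbinol carbon, which becomes C2), trifluoroacetate reopens the strained aziridinium at the ring carbon (SN2, inversion, which becomes C3), and the reversible sequence drains to the less strained six-membered ring, so the octahydroindole becomes the cis-decahydroquinoline with 2R and 3R fixed stereospecifically.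

Step 11
Reactants: 19 (2R,3R,4aR,5R,8aS)-1-benzyl-2-methyl-5-[(5R)-5-(tert-butyldimethylsilyloxy)octyl]decahydroquinolin-3-ol
Product: 21 tert-butyl (2R,3R,4aR,5R,8aS)-3-hydroxy-2-methyl-5-[(5R)-5-(tert-butyldimethylsilyloxy)octyl]octahydroquinoline-1(2H)-carboxylate, via secondary amine 20 (not isolated)
Conditions: H2 (1 atm), Pd(OH)2 on carbon (20 wt%), Boc2O (2 equiv), EtOAc, rt to 45 °C
Reagents that add atoms: di-tert-butyl dicarbonate, CC(C)(C)OC(=O)OC(=O)OC(C)(C)C
Why: N-Benzyl hydrogenolysis with in situ Boc protection removes the nitrogen lone pair, so the coming substitution at C3 cannot pass through the aziridinium (which would give retention); EtOAc keeps the TBS ether intact.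

Step 12
Reactants: 21 tert-butyl (2R,3R,4aR,5R,8aS)-3-hydroxy-2-methyl-5-[(5R)-5-(tert-butyldimethylsilyloxy)octyl]octahydroquinoline-1(2H)-carboxylate; 22 (2E)-oct-2-enoic acid
Product: 23 tert-butyl (2R,3S,4aR,5R,8aS)-2-methyl-3-[(2E)-oct-2-enoyloxy]-5-[(5R)-5-(tert-butyldimethylsilyloxy)octyl]octahydroquinoline-1(2H)-carboxylate
Conditions: 22 (2 equiv), PPh3 (2 equiv), DIAD (2 equiv), toluene, 0 °C to rt
Reagents that add atoms: none
Why: Mitsunobu esterification: the octenoate displaces the oxyphosphonium of the C3–OH from the face anti to the C2 methyl with SN2 inversion, which installs the acyl group and turns 3R into the required 3S (ester trans to the methyl) in one operation.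

Step 13
Reactants: 23 tert-butyl (2R,3S,4aR,5R,8aS)-2-methyl-3-[(2E)-oct-2-enoyloxy]-5-[(5R)-5-(tert-butyldimethylsilyloxy)octyl]octahydroquinoline-1(2H)-carboxylate
Product: 24 (2R,3S,4aR,5R,8aS)-5-[(5R)-5-hydroxyoctyl]-2-methyldecahydroquinolin-3-yl (2E)-oct-2-enoate
Conditions: TFA/CH2Cl2/H2O (10:10:1), 0 °C to rt; then aq NaHCO3
Reagents that add atoms: none
Why: Acidolytic global deprotection: aqueous TFA cleaves the Boc carbamate and the TBS ether together while the protonated amine cannot attack the enoate.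

## Compound list

1 | (R)-2-propyloxirane | CCC[C@@H]1CO1 | starting material
2 | allylmagnesium bromide | C=CC[Mg]Br | starting material
3 | (R)-oct-7-en-4-ol | CCC[C@@H](O)CCC=C | intermediate
4 | tert-butyldimethyl{[(4R)-oct-7-en-4-yl]oxy}silane | CCC[C@@H](O[Si](C)(C)C(C)(C)C)CCC=C | intermediate
5 | ethyl 4-bromo-1H-indole-2-carboxylate | CCOC(=O)c1cc2c(Br)cccc2[nH]1 | starting material
6 | 9-[(5R)-5-(tert-butyldimethylsilyloxy)octyl]-9-borabicyclo[3.3.1]nonane | CCC[C@@H](O[Si](C)(C)C(C)(C)C)CCCCB1C2CCCC1CCC2 | intermediate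
7 | ethyl 4-[(5R)-5-(tert-butyldimethylsilyloxy)octyl]-1H-indole-2-carboxylate | CCOC(=O)c1cc2c(CCCC[C@H](O[Si](C)(C)C(C)(C)C)CCC)cccc2[nH]1 | intermediate
8 | 1-tert-butyl 2-ethyl 4-[(5R)-5-(tert-butyldimethylsilyloxy)octyl]-1H-indole-1,2-dicarboxylate | CCOC(=O)c1cc2c(CCCC[C@H](O[Si](C)(C)C(C)(C)C)CCC)cccc2n1C(=O)OC(C)(C)C | intermediate
9 | 1-tert-butyl 2-ethyl (2S)-4-[(5R)-5-(tert-butyldimethylsilyloxy)octyl]-2,3-dihydro-1H-indole-1,2-dicarboxylate | CCOC(=O)[C@@H]1Cc2c(CCCC[C@H](O[Si](C)(C)C(C)(C)C)CCC)cccc2N1C(=O)OC(C)(C)C | intermediate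
10 | 1-tert-butyl 2-ethyl (2S,3aR,4R,7aS)-4-[(5R)-5-(tert-butyldimethylsilyloxy)octyl]octahydro-1H-indole-1,2-dicarboxylate | CCOC(=O)[C@@H]1C[C@@H]2[C@H](CCCC[C@H](O[Si](C)(C)C(C)(C)C)CCC)CCC[C@@H]2N1C(=O)OC(C)(C)C | intermediate
11 | tert-butyl (2S,3aR,4R,7aS)-2-[methoxy(methyl)carbamoyl]-4-[(5R)-5-(tert-butyldimethylsilyloxy)octyl]octahydro-1H-indole-1-carboxylate (Weinreb amide) | CON(C)C(=O)[C@@H]1C[C@@H]2[C@H](CCCC[C@H](O[Si](C)(C)C(C)(C)C)CCC)CCC[C@@H]2N1C(=O)OC(C)(C)C | intermediate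
12 | tert-butyl (2S,3aR,4R,7aS)-2-acetyl-4-[(5R)-5-(tert-butyldimethylsilyloxy)octyl]octahydro-1H-indole-1-carboxylate | CC(=O)[C@@H]1C[C@@H]2[C@H](CCCC[C@H](O[Si](C)(C)C(C)(C)C)CCC)CCC[C@@H]2N1C(=O)OC(C)(C)C | intermediate
13 | tert-butyl (2S,3aR,4R,7aS)-2-[(1S)-1-hydroxyethyl]-4-[(5R)-5-(tert-butyldimethylsilyloxy)octyl]octahydro-1H-indole-1-carboxylate | C[C@H](O)[C@@H]1C[C@@H]2[C@H](CCCC[C@H](O[Si](C)(C)C(C)(C)C)CCC)CCC[C@@H]2N1C(=O)OC(C)(C)C | intermediate
14 | (1S)-1-[(2S,3aR,4R,7aS)-4-[(5R)-5-(tert-butyldimethylsilyloxy)octyl]octahydro-1H-indol-2-yl]ethan-1-ol | C[C@H](O)[C@@H]1C[C@@H]2[C@H](CCCC[C@H](O[Si](C)(C)C(C)(C)C)CCC)CCC[C@@H]2N1 | intermediate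
15 | (1S)-1-[(2S,3aR,4R,7aS)-1-benzyl-4-[(5R)-5-(tert-butyldimethylsilyloxy)octyl]octahydro-1H-indol-2-yl]ethan-1-ol | C[C@H](O)[C@@H]1C[C@@H]2[C@H](CCCC[C@H](O[Si](C)(C)C(C)(C)C)CCC)CCC[C@@H]2N1Cc1ccccc1 | intermediate
16 | (1S)-1-[(2S,3aR,4R,7aS)-1-benzyl-4-[(5R)-5-(tert-butyldimethylsilyloxy)octyl]octahydro-1H-indol-2-yl]ethyl trifluoroacetate | C[C@H](OC(=O)C(F)(F)F)[C@@H]1C[C@@H]2[C@H](CCCC[C@H](O[Si](C)(C)C(C)(C)C)CCC)CCC[C@@H]2N1Cc1ccccc1 | intermediate
17 | N-benzyl aziridinium ion bridging N1, C2 and the former carbinol carbon (CH–CH3) of the octahydroindole, trifluoroacetate salt | C[C@@H]1[C@@H]2C[C@@H]3[C@H](CCCC[C@H](O[Si](C)(C)C(C)(C)C)CCC)CCC[C@@H]3[N@+]12Cc1ccccc1.[O-]C(=O)C(F)(F)F | intermediate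
18 | (2R,3R,4aR,5R,8aS)-1-benzyl-2-methyl-5-[(5R)-5-(tert-butyldimethylsilyloxy)octyl]decahydroquinolin-3-yl trifluoroacetate | O=C(O[C@@H]1C[C@@H]2[C@H](CCCC[C@H](O[Si](C)(C)C(C)(C)C)CCC)CCC[C@@H]2N(Cc3ccccc3)[C@@H]1C)C(F)(F)F | intermediate
19 | (2R,3R,4aR,5R,8aS)-1-benzyl-2-methyl-5-[(5R)-5-(tert-butyldimethylsilyloxy)octyl]decahydroquinolin-3-ol | O[C@@H]1C[C@@H]2[C@H](CCCC[C@H](O[Si](C)(C)C(C)(C)C)CCC)CCC[C@@H]2N(Cc3ccccc3)[C@@H]1C | intermediate
20 | (2R,3R,4aR,5R,8aS)-2-methyl-5-[(5R)-5-(tert-butyldimethylsilyloxy)octyl]decahydroquinolin-3-ol | O[C@@H]1C[C@@H]2[C@H](CCCC[C@H](O[Si](C)(C)C(C)(C)C)CCC)CCC[C@@H]2N[C@@H]1C | intermediate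
21 | tert-butyl (2R,3R,4aR,5R,8aS)-3-hydroxy-2-methyl-5-[(5R)-5-(tert-butyldimethylsilyloxy)octyl]octahydroquinoline-1(2H)-carboxylate | O[C@@H]1C[C@@H]2[C@H](CCCC[C@H](O[Si](C)(C)C(C)(C)C)CCC)CCC[C@@H]2N(C(=O)OC(C)(C)C)[C@@H]1C | intermediate
22 | (2E)-oct-2-enoic acid | CCCCC/C=C/C(=O)O | starting material
23 | tert-butyl (2R,3S,4aR,5R,8aS)-2-methyl-3-[(2E)-oct-2-enoyloxy]-5-[(5R)-5-(tert-butyldimethylsilyloxy)octyl]octahydroquinoline-1(2H)-carboxylate | CCCCC/C=C/C(=O)O[C@H]1C[C@@H]2[C@H](CCCC[C@H](O[Si](C)(C)C(C)(C)C)CCC)CCC[C@@H]2N(C(=O)OC(C)(C)C)[C@@H]1C | intermediate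
24 | (2R,3S,4aR,5R,8aS)-5-[(5R)-5-hydroxyoctyl]-2-methyldecahydroquinolin-3-yl (2E)-oct-2-enoate | CCCCC/C=C/C(=O)O[C@H]1C[C@@H]2[C@H](CCCC[C@H](O)CCC)CCC[C@@H]2N[C@@H]1C | target

## Count and risk

Total steps: 13. Longest linear sequence: 13 steps (1 to 24; the indole 5 joins at step 3).

Steps most likely to fail:

Step 12 (Mitsunobu at a crowded ring carbinol; elimination or no reaction). The fallback sets out from 21 and comes back at 23. Chloromethanesulfonyl chloride and pyridine convert 21 into tert-butyl (2R,3R,4aR,5R,8aS)-3-[(chloromethanesulfonyl)oxy]-2-methyl-5-[(5R)-5-(tert-butyldimethylsilyloxy)octyl]octahydroquinoline-1(2H)-carboxylate F7, a small, isolable leaving group made for SN2 at hindered secondary carbons. Acid 22 and Cs2CO3 give cesium (2E)-oct-2-enoate F8, which displaces the sulfonate (18-crown-6, toluene, 80 °C) with inversion to give 23. The activation thus moves from a bulky oxyphosphonium formed in situ to a pre-formed sulfonate and a naked carboxylate.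

Step 5 (enantioselectivity on a 4-alkyl indole-2-ester is unproven). The fallback sets out from 5 and comes back at 9, resolving the core before the side chain is attached. Reduction of 5 (Sn, HCl, EtOH) gives ethyl (2RS)-4-bromo-2,3-dihydro-1H-indole-2-carboxylate F1. A subtilisin-type protease in pH 8 buffer, the enzyme class used to resolve indoline-2-carboxylic esters, hydrolyses the 2R ester and leaves ethyl (2S)-4-bromo-2,3-dihydro-1H-indole-2-carboxylate F2. Boc2O gives 1-tert-butyl 2-ethyl (2S)-4-bromo-2,3-dihydro-1H-indole-1,2-dicarboxylate F3, and B-alkyl Suzuki coupling of F3 with borane 6 (made from 4 as in step 3) gives 9.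

Step 10 (ionisation of the crowded, concave trifluoroacetate may be slow or stop at a pyrrolidine/piperidine mixture). The fallback sets out from 15 and comes back at 19 through a halide relay. MsCl and Et3N (CH2Cl2, −20 °C) give (1S)-1-[(2S,3aR,4R,7aS)-1-benzyl-4-[(5R)-5-(tert-butyldimethylsilyloxy)octyl]octahydro-1H-indol-2-yl]ethyl methanesulfonate F4. This ionises already in the cold to the aziridinium chloride F5 (the cation of 17). Chloride, a reversible nucleophile, opens it, and on warming (toluene, 80 °C) the mixture settles on the six-membered (2R,3R,4aR,5R,8aS)-1-benzyl-3-chloro-2-methyl-5-[(5R)-5-(tert-butyldimethylsilyloxy)octyl]decahydroquinoline F6. Silver trifluoroacetate (THF, 50 °C) then removes the chloride irreversibly to give 17 and from it 18, and aqueous NaOH gives 19, with the C3 configuration kept by double inversion.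

## Further compounds

F1 | step 5 | ethyl (2RS)-4-bromo-2,3-dihydro-1H-indole-2-carboxylate (racemate) | CCOC(=O)C1Cc2c(Br)cccc2N1
F2 | step 5 | ethyl (2S)-4-bromo-2,3-dihydro-1H-indole-2-carboxylate | CCOC(=O)[C@@H]1Cc2c(Br)cccc2N1
F3 | step 5 | 1-tert-butyl 2-ethyl (2S)-4-bromo-2,3-dihydro-1H-indole-1,2-dicarboxylate | CCOC(=O)[C@@H]1Cc2c(Br)cccc2N1C(=O)OC(C)(C)C
F4 | step 10 | (1S)-1-[(2S,3aR,4R,7aS)-1-benzyl-4-[(5R)-5-(tert-butyldimethylsilyloxy)octyl]octahydro-1H-indol-2-yl]ethyl methanesulfonate | C[C@H](OS(C)(=O)=O)[C@@H]1C[C@@H]2[C@H](CCCC[C@H](O[Si](C)(C)C(C)(C)C)CCC)CCC[C@@H]2N1Cc1ccccc1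
F5 | step 10 | N-benzyl aziridinium ion of 17 as its chloride | C[C@@H]1[C@@H]2C[C@@H]3[C@H](CCCC[C@H](O[Si](C)(C)C(C)(C)C)CCC)CCC[C@@H]3[N@+]12Cc1ccccc1.[Cl-]
F6 | step 10 | (2R,3R,4aR,5R,8aS)-1-benzyl-3-chloro-2-methyl-5-[(5R)-5-(tert-butyldimethylsilyloxy)octyl]decahydroquinoline | Cl[C@@H]1C[C@@H]2[C@H](CCCC[C@H](O[Si](C)(C)C(C)(C)C)CCC)CCC[C@@H]2N(Cc3ccccc3)[C@@H]1C
F7 | step 12 | tert-butyl (2R,3R,4aR,5R,8aS)-3-[(chloromethanesulfonyl)oxy]-2-methyl-5-[(5R)-5-(tert-butyldimethylsilyloxy)octyl]octahydroquinoline-1(2H)-carboxylate | ClCS(=O)(=O)O[C@@H]1C[C@@H]2[C@H](CCCC[C@H](O[Si](C)(C)C(C)(C)C)CCC)CCC[C@@H]2N(C(=O)OC(C)(C)C)[C@@H]1C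
F8 | step 12 | cesium (2E)-oct-2-enoate | CCCCC/C=C/C(=O)[O-].[Cs+]
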